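The synthesis rests on cutting the two adjacent bonds on the catechol ring (ring B of the luteolin half). These are C6'–C6 to flavanone ring A and C1'–C2 to the flavone pyrone. C1' and C6' lie opposite O3' and O4', so this ring is a symmetric 4,5-dioxygenated benzyne. In one operation a phloroglucinol-derived aryl Grignard reagent adds to that aryne, which magnesium frees from the dibenzyl ether of 4,5-dibromocatechol. CO2 then carboxylates the resulting biaryl Grignard. The nucleophile carries benzyl groups on both ortho oxygens and a methoxymethyl group on the para oxygen only. That oxygen therefore emerges alone later and becomes O1 of the 6-linked (2R)-flavanone.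

Key step: step 6

Remark: the stereodescriptor of the target corresponds to 2R (the antipode of the usual natural flavanone series); the C6–C6' biaryl axis carries no descriptor and is treated as configurationally undefined, so any rotamer mixtures of protected intermediates are carried forward together.

Step 1
Reactants: 1 phloroglucinol
Product: 2 5-(methoxymethoxy)benzene-1,3-diol
Conditions: MOMCl (1 equiv), K2CO3 (1.2 equiv), acetone, 0 °C to rt; 1 used in threefold excess
Reagents that add atoms: chloromethyl methyl ether, COCCl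
Why: Williamson-type O-alkylation of a phenoxide, in which the excess of the cheap symmetric triol should make the mono-ether the main alkylated product and unreacted 1 is removed by aqueous washing and chromatography.

Step 2
Reactants: 2 5-(methoxymethoxy)benzene-1,3-diol
Product: 3 2-iodo-5-(methoxymethoxy)benzene-1,3-diol
Conditions: I2 (1.0 equiv), NaHCO3 (1.1 equiv), THF–H2O 1:1, 0 °C
Reagents that add atoms: iodine, II
Why: Bicarbonate-buffered electrophilic aromatic iodination, which on resorcinol and its 5-substituted congeners places iodine at C2 between the two free hydroxyls, so the halogen marks the carbon para to the acetal oxygen while the buffer suppresses acid-induced iodine migration.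

Step 3
Reactants: 3 2-iodo-5-(methoxymethoxy)benzene-1,3-diol
Product: 4 1,3-bis(benzyloxy)-2-iodo-5-(methoxymethoxy)benzene
Conditions: BnBr (2.2 equiv), K2CO3 (3 equiv), DMF, rt
Reagents that add atoms: benzyl bromide, BrCc1ccccc1
Why: Williamson ether synthesis on the two phenols flanking the iodine, as is routine for 2-iodoresorcinols, with the acetal and the C–I bond inert to carbonate.

Step 4
Reactants: 5 4,5-dibromobenzene-1,2-diol
Product: 6 1,2-bis(benzyloxy)-4,5-dibromobenzene
Conditions: BnBr (2.2 equiv), K2CO3 (3 equiv), DMF, 50 °C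
Reagents that add atoms: benzyl bromide, BrCc1ccccc1
Why: Williamson ether synthesis on a catechol, giving a symmetric aryne precursor whose ethers tolerate magnesium and Grignard reagents and fall in the final hydrogenolysis.

Step 5
Reactants: 4 1,3-bis(benzyloxy)-2-iodo-5-(methoxymethoxy)benzene
Product: 7 [2,6-bis(benzyloxy)-4-(methoxymethoxy)phenyl]magnesium iodide
Conditions: Mg turnings (1.3 equiv), LiCl (1.2 equiv), THF, 25–40 °C; decanted, titrated, used as the THF solution
Reagents that add atoms: magnesium, [Mg]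
Why: Grignard formation by direct insertion of magnesium into an aryl iodide, chosen over halogen–metal exchange because it leaves no alkyl halide that could become a competing nucleophile in the next step, the flanking ether oxygens stabilising the reagent by chelation.

Step 6
Reactants: 7 [2,6-bis(benzyloxy)-4-(methoxymethoxy)phenyl]magnesium iodide; 6 1,2-bis(benzyloxy)-4,5-dibromobenzene; 8 carbon dioxide
Product: 12 4,5-bis(benzyloxy)-2-[2,6-bis(benzyloxy)-4-(methoxymethoxy)phenyl]benzoic acid, via 2-bromo-4,5-bis(benzyloxy)phenylmagnesium bromide 9 (not isolated), via 4,5-bis(benzyloxy)benzyne 10 (not isolated), via 2-biarylmagnesium iodide 11 (not isolated)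
Conditions: 7 (1.5 equiv), Mg turnings (1.5 equiv), THF, 60 °C, 6 in THF added by syringe pump over 3 h, then 1 h; dry CO2 gas, −10 °C to rt; cold 1 M HCl to pH 3
Reagents that add atoms: none
Why: Magnesium inserts into one C–Br bond of 6 to give 9, which loses MgBr2 at 60 °C to release aryne 10; 7 carbometallates the strained triple bond, forming the future C6–C6' biaryl bond and leaving 11, whose C–Mg bond is carboxylated by 8 to install the future flavone C2. The closest known reaction type is the addition of hindered aryl Grignard reagents to arynes generated from ortho-dihaloarenes and magnesium, followed by electrophilic quench of the 2-biaryl Grignard, as used for biaryl phosphine ligands and terphenyl carboxylic acids. No ring is closed and no stereocentre is created. No regiochemical choice exists, because 10 has a mirror plane bisecting its triple bond and 7 is symmetric about its C–Mg axis. The selectivity required is chemoselective capture of 10 by 7 rather than by 9 or 11, which is secured by slow addition of 6 into an excess of 7 and by the greater steric shielding of the C–Mg bond in 11. The tri-ortho-substituted biaryl bond is thus made by addition to a very reactive acceptor, and the benzyl groups on both ortho oxygens prevent those oxygens from later attacking the new carboxyl carbon.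

Step 7
Reactants: 13 2',4',6'-trihydroxyacetophenone
Product: 14 1-[2,4-bis(benzyloxy)-6-hydroxyphenyl]ethanone
Conditions: BnBr (2.05 equiv), K2CO3 (2.2 equiv), DMF, rt to 40 °C
Reagents that add atoms: benzyl bromide, BrCc1ccccc1
Why: Selective Williamson benzylation, in which one hydroxyl stays hydrogen-bonded to the acetyl carbonyl, is the least nucleophilic and remains free when only two equivalents of halide are offered.

Step 8
Reactants: 12 4,5-bis(benzyloxy)-2-[2,6-bis(benzyloxy)-4-(methoxymethoxy)phenyl]benzoic acid; 14 1-[2,4-bis(benzyloxy)-6-hydroxyphenyl]ethanone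
Product: 15 2-acetyl-3,5-bis(benzyloxy)phenyl 4,5-bis(benzyloxy)-2-[2,6-bis(benzyloxy)-4-(methoxymethoxy)phenyl]benzoate
Conditions: DCC (1.3 equiv), DMAP (0.3 equiv), CH2Cl2, rt
Reagents that add atoms: none
Why: Steglich esterification, which activates the ortho-aryl benzoic acid under neutral conditions that spare the acetal and avoids an acid chloride that a neighbouring ether oxygen could attack.

Step 9
Reactants: 15 2-acetyl-3,5-bis(benzyloxy)phenyl 4,5-bis(benzyloxy)-2-[2,6-bis(benzyloxy)-4-(methoxymethoxy)phenyl]benzoate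
Product: 16 1-[2,4-bis(benzyloxy)-6-hydroxyphenyl]-3-{4,5-bis(benzyloxy)-2-[2,6-bis(benzyloxy)-4-(methoxymethoxy)phenyl]phenyl}propane-1,3-dione
Conditions: LiN(SiMe3)2 (3 equiv), THF, −78 °C to 0 °C; AcOH quench
Reagents that add atoms: none
Why: Baker–Venkataraman rearrangement, in which the lithium enolate of the acetyl group attacks the adjacent aryl ester through a six-membered transition state and the aroyl group moves from O to C, the non-nucleophilic amide base excluding simple ester cleavage.

Step 10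
Reactants: 16 1-[2,4-bis(benzyloxy)-6-hydroxyphenyl]-3-{4,5-bis(benzyloxy)-2-[2,6-bis(benzyloxy)-4-(methoxymethoxy)phenyl]phenyl}propane-1,3-dione
Product: 17 5,7-bis(benzyloxy)-2-{4,5-bis(benzyloxy)-2-[2,6-bis(benzyloxy)-4-hydroxyphenyl]phenyl}-4H-chromen-4-one
Conditions: conc. HCl (cat.), MeOH–THF 1:1, 55 °C
Reagents that add atoms: none
Why: Acid-catalysed cyclodehydration of an o-hydroxyaryl 1,3-diketone to the flavone, with acetal exchange of the single MOM ether in the same pot; because both oxygens ortho to the biaryl bond are benzylated, no second phenol can compete for the aroyl carbonyl, and the para oxygen is the only one set free.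

Step 11
Reactants: 17 5,7-bis(benzyloxy)-2-{4,5-bis(benzyloxy)-2-[2,6-bis(benzyloxy)-4-hydroxyphenyl]phenyl}-4H-chromen-4-one
Product: 19 2-{2-[3-acetyl-2,6-bis(benzyloxy)-4-hydroxyphenyl]-4,5-bis(benzyloxy)phenyl}-5,7-bis(benzyloxy)-4H-chromen-4-one, via aryl acetate 18 (not isolated)
Conditions: Ac2O (3 equiv), BF3·OEt2 (5 equiv), CH2Cl2, 0 °C to 35 °C; aq. NaOAc work-up
Reagents that add atoms: acetic anhydride, CC(=O)OC(C)=O
Why: Lewis-acid-promoted O-acetylation and Fries rearrangement (overall a Friedel–Crafts C-acylation) on the most electron-rich ring, the only oxygenated one attached to no carbonyl group; its two open positions are equivalent and both lie ortho to the free hydroxyl, so one regioisomer should result and the first acyl group shuts off a second acylation.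

Step 12
Reactants: 19 2-{2-[3-acetyl-2,6-bis(benzyloxy)-4-hydroxyphenyl]-4,5-bis(benzyloxy)phenyl}-5,7-bis(benzyloxy)-4H-chromen-4-one
Product: 21 5,7-bis(benzyloxy)-6-{4,5-bis(benzyloxy)-2-[5,7-bis(benzyloxy)-4-oxo-4H-chromen-2-yl]phenyl}-4H-chromen-4-one, via enaminone 20 (not isolated)
Conditions: Me2NCH(OMe)2 (3 equiv), toluene, 95 °C; evaporation; conc. HCl, CH2Cl2, rt
Reagents that add atoms: N,N-dimethylformamide dimethyl acetal, COC(OC)N(C)C
Why: Standard enaminone chromone synthesis (condensation of the methyl ketone with the amide acetal, then acid-induced addition–elimination by the neighbouring phenol); the only free hydroxyl is the one para to the biaryl bond, so it becomes O1 and the aryl substituent is locked at C6 rather than C8.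

Step 13
Reactants: 21 5,7-bis(benzyloxy)-6-{4,5-bis(benzyloxy)-2-[5,7-bis(benzyloxy)-4-oxo-4H-chromen-2-yl]phenyl}-4H-chromen-4-one; 22 4-(benzyloxy)phenylboronic acid
Product: 23 (2R)-5,7-bis(benzyloxy)-2-[4-(benzyloxy)phenyl]-6-{4,5-bis(benzyloxy)-2-[5,7-bis(benzyloxy)-4-oxo-4H-chromen-2-yl]phenyl}-2,3-dihydro-4H-chromen-4-one
Conditions: 22 (2.5 equiv), Pd(OCOCF3)2 (10 mol %), (S)-4-tert-butyl-2-(pyridin-2-yl)-4,5-dihydrooxazole (12 mol %), NH4PF6 (30 mol %), H2O (5 equiv), ClCH2CH2Cl, 60 °C
Reagents that add atoms: none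
Why: Palladium-catalysed enantioselective conjugate addition of an arylboronic acid to a chromone, in which the cationic aryl–palladium complex of the pyridine–oxazoline ligand inserts the C2=C3 bond from the face left open by the tert-butyl group; by the model that holds for cyclic enones this should set C2 as R with the (S)-ligand (the antipodal ligand is equally available should a simple model chromone show the opposite sense), the flavone stays inert because its β-carbon is fully substituted and shielded, and the base-free medium avoids retro-oxa-Michael opening.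

Step 14
Reactants: 23 (2R)-5,7-bis(benzyloxy)-2-[4-(benzyloxy)phenyl]-6-{4,5-bis(benzyloxy)-2-[5,7-bis(benzyloxy)-4-oxo-4H-chromen-2-yl]phenyl}-2,3-dihydro-4H-chromen-4-one
Product: 24 (2R)-6-[2-(5,7-dihydroxy-4-oxo-4H-chromen-2-yl)-4,5-dihydroxyphenyl]-5,7-dihydroxy-2-(4-hydroxyphenyl)-2,3-dihydro-4H-chromen-4-one
Conditions: H2 (1 atm), 10% Pd/C, THF–MeOH 1:1, rt; filtration, evaporation below 30 °C
Reagents that add atoms: none
Why: Catalytic hydrogenolysis of all seven benzyl ethers under neutral conditions, so that neither acid nor base is present to open the pyranone by retro-oxa-Michael reaction and C2 should keep its R configuration.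

Compound list
1 | phloroglucinol | Oc1cc(O)cc(O)c1 | starting material
2 | 5-(methoxymethoxy)benzene-1,3-diol | COCOc1cc(O)cc(O)c1 | intermediate
3 | 2-iodo-5-(methoxymethoxy)benzene-1,3-diol | COCOc1cc(O)c(I)c(O)c1 | intermediate
4 | 1,3-bis(benzyloxy)-2-iodo-5-(methoxymethoxy)benzene | COCOc1cc(OCc2ccccc2)c(I)c(OCc2ccccc2)c1 | intermediate
5 | 4,5-dibromobenzene-1,2-diol | Oc1cc(Br)c(Br)cc1O | starting material
6 | 1,2-bis(benzyloxy)-4,5-dibromobenzene | Brc1cc(OCc2ccccc2)c(OCc2ccccc2)cc1Br | intermediate
7 | [2,6-bis(benzyloxy)-4-(methoxymethoxy)phenyl]magnesium iodide | COCOc1cc(OCc2ccccc2)c([Mg]I)c(OCc2ccccc2)c1 | intermediate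
8 | carbon dioxide | O=C=O | starting material
9 | 2-bromo-4,5-bis(benzyloxy)phenylmagnesium bromide | Br[Mg]c1cc(OCc2ccccc2)c(OCc2ccccc2)cc1Br | intermediate
10 | 4,5-bis(benzyloxy)benzyne | C1#CC=C(OCc2ccccc2)C(OCc2ccccc2)=C1 | intermediate
11 | {4,5-bis(benzyloxy)-2-[2,6-bis(benzyloxy)-4-(methoxymethoxy)phenyl]phenyl}magnesium iodide | I[Mg]c1cc(OCc2ccccc2)c(OCc2ccccc2)cc1-c1c(OCc2ccccc2)cc(OCOC)cc1OCc1ccccc1 | intermediate
12 | 4,5-bis(benzyloxy)-2-[2,6-bis(benzyloxy)-4-(methoxymethoxy)phenyl]benzoic acid | OC(=O)c1cc(OCc2ccccc2)c(OCc2ccccc2)cc1-c1c(OCc2ccccc2)cc(OCOC)cc1OCc1ccccc1 | intermediate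
13 | 2',4',6'-trihydroxyacetophenone | CC(=O)c1c(O)cc(O)cc1O | starting material
14 | 1-[2,4-bis(benzyloxy)-6-hydroxyphenyl]ethanone | CC(=O)c1c(O)cc(OCc2ccccc2)cc1OCc1ccccc1 | intermediate
15 | 2-acetyl-3,5-bis(benzyloxy)phenyl 4,5-bis(benzyloxy)-2-[2,6-bis(benzyloxy)-4-(methoxymethoxy)phenyl]benzoate | CC(=O)c1c(OC(=O)c2cc(OCc3ccccc3)c(OCc3ccccc3)cc2-c2c(OCc3ccccc3)cc(OCOC)cc2OCc2ccccc2)cc(OCc2ccccc2)cc1OCc1ccccc1 | intermediate
16 | 1-[2,4-bis(benzyloxy)-6-hydroxyphenyl]-3-{4,5-bis(benzyloxy)-2-[2,6-bis(benzyloxy)-4-(methoxymethoxy)phenyl]phenyl}propane-1,3-dione | O=C(CC(=O)c1cc(OCc2ccccc2)c(OCc2ccccc2)cc1-c1c(OCc2ccccc2)cc(OCOC)cc1OCc1ccccc1)c1c(O)cc(OCc2ccccc2)cc1OCc1ccccc1 | intermediate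
17 | 5,7-bis(benzyloxy)-2-{4,5-bis(benzyloxy)-2-[2,6-bis(benzyloxy)-4-hydroxyphenyl]phenyl}-4H-chromen-4-one | O=c1cc(-c2cc(OCc3ccccc3)c(OCc3ccccc3)cc2-c2c(OCc3ccccc3)cc(O)cc2OCc2ccccc2)oc2cc(OCc3ccccc3)cc(OCc3ccccc3)c12 | intermediate
18 | 3,5-bis(benzyloxy)-4-{4,5-bis(benzyloxy)-2-[5,7-bis(benzyloxy)-4-oxo-4H-chromen-2-yl]phenyl}phenyl acetate | O=c1cc(-c2cc(OCc3ccccc3)c(OCc3ccccc3)cc2-c2c(OCc3ccccc3)cc(OC(C)=O)cc2OCc2ccccc2)oc2cc(OCc3ccccc3)cc(OCc3ccccc3)c12 | intermediate
19 | 2-{2-[3-acetyl-2,6-bis(benzyloxy)-4-hydroxyphenyl]-4,5-bis(benzyloxy)phenyl}-5,7-bis(benzyloxy)-4H-chromen-4-one | O=c1cc(-c2cc(OCc3ccccc3)c(OCc3ccccc3)cc2-c2c(OCc3ccccc3)c(C(C)=O)c(O)cc2OCc2ccccc2)oc2cc(OCc3ccccc3)cc(OCc3ccccc3)c12 | intermediate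
20 | (E)-3-(dimethylamino)prop-2-enoyl analogue of 19 (enaminone in place of the acetyl group) | O=c1cc(-c2cc(OCc3ccccc3)c(OCc3ccccc3)cc2-c2c(OCc3ccccc3)c(C(=O)/C=C/N(C)C)c(O)cc2OCc2ccccc2)oc2cc(OCc3ccccc3)cc(OCc3ccccc3)c12 | intermediate
21 | 5,7-bis(benzyloxy)-6-{4,5-bis(benzyloxy)-2-[5,7-bis(benzyloxy)-4-oxo-4H-chromen-2-yl]phenyl}-4H-chromen-4-one | O=c1ccoc2cc(OCc3ccccc3)c(-c3cc(OCc4ccccc4)c(OCc4ccccc4)cc3-c3cc(=O)c4c(OCc5ccccc5)cc(OCc5ccccc5)cc4o3)c(OCc3ccccc3)c12 | intermediate
22 | 4-(benzyloxy)phenylboronic acid | OB(O)c1ccc(OCc2ccccc2)cc1 | starting material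
23 | (2R)-5,7-bis(benzyloxy)-2-[4-(benzyloxy)phenyl]-6-{4,5-bis(benzyloxy)-2-[5,7-bis(benzyloxy)-4-oxo-4H-chromen-2-yl]phenyl}-2,3-dihydro-4H-chromen-4-one | O=C1C[C@H](c2ccc(OCc3ccccc3)cc2)Oc2cc(OCc3ccccc3)c(-c3cc(OCc4ccccc4)c(OCc4ccccc4)cc3-c3cc(=O)c4c(OCc5ccccc5)cc(OCc5ccccc5)cc4o3)c(OCc3ccccc3)c21 | intermediate
24 | (2R)-6-[2-(5,7-dihydroxy-4-oxo-4H-chromen-2-yl)-4,5-dihydroxyphenyl]-5,7-dihydroxy-2-(4-hydroxyphenyl)-2,3-dihydro-4H-chromen-4-one | O=C1C[C@H](c2ccc(O)cc2)Oc2cc(O)c(-c3cc(O)c(O)cc3-c3cc(=O)c4c(O)cc(O)cc4o3)c(O)c21 | target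

Total step count: 14. Longest linear sequence: 12 steps (steps 1, 2, 3, 5, 6, 8, 9, 10, 11, 12, 13, 14).

Steps most likely to fail

Step 6 (aryne union).
- **What may go wrong:** magnesium may insert sluggishly into the electron-rich dibromide. The aryne may be captured by the bromoaryl Grignard or by the biaryl Grignard instead of by 7, which leads to oligomerisation. The biaryl Grignard may also be protonated before carboxylation.
- **Fallback:** cross-coupling instead of aryne chemistry, setting out from 6 and 7 and returning at 12. Compound 6 undergoes a single bromine–magnesium exchange with i-PrMgCl·LiCl in THF at −20 °C. At that temperature 2-bromo-4,5-bis(benzyloxy)phenylmagnesium chloride F1 does not yet eliminate, and methyl chloroformate converts it into methyl 4,5-bis(benzyloxy)-2-bromobenzoate F2. Compound 7 is transmetallated with ZnCl2 to [2,6-bis(benzyloxy)-4-(methoxymethoxy)phenyl]zinc chloride F3. Negishi coupling of the two partners (Pd2(dba)3, RuPhos, THF, 65 °C) gives methyl 4,5-bis(benzyloxy)-2-[2,6-bis(benzyloxy)-4-(methoxymethoxy)phenyl]benzoate F4. Saponification (KOH, THF–MeOH–H2O, 60 °C) then delivers 12.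

Step 13 (enantioselective conjugate addition).
- **What may go wrong:** migratory insertion into the electron-rich chromone, which carries a peri substituent and a 6-aryl group, may be slow. The electron-rich boronic acid may protodeboronate in competition. The neighbouring biaryl axis may erode facial selectivity.
- **Fallback:** chalcone cyclisation and resolution instead of asymmetric catalysis, setting out from 19 and returning at 23. Claisen–Schmidt condensation of 19 with 4-(benzyloxy)benzaldehyde (KOH, EtOH–THF, rt) gives the (E)-2'-hydroxychalcone F5. Oxa-Michael ring closure (NaOAc, EtOH, reflux) gives the racemic heptabenzyl flavanone F6. Preparative chromatography on a polysaccharide chiral stationary phase separates 23 from the (2S)-enantiomer F7. The latter is re-equilibrated with mild base through the chalcone and recycled.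

Step 11 (C-acetylation).
- **What may go wrong:** the Lewis acid may remove or shift benzyl groups, especially those peri to a carbonyl. The reaction may also stall at the O-acetate stage.
- **Fallback:** base-mediated ortho-formylation and homologation instead of Lewis-acid acylation, setting out from 17 and returning at 19. Magnesium-phenoxide-directed formylation (MgCl2, Et3N, paraformaldehyde, MeCN, reflux) gives the salicylaldehyde F8. Addition of MeMgBr (2.5 equiv, THF, −78 °C) to the aldehyde, by far the most electrophilic carbonyl present, gives the 1-arylethanol F9. Benzylic oxidation with MnO2 in CH2Cl2 then delivers 19.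

Further compounds
F1 | step 6 | 2-bromo-4,5-bis(benzyloxy)phenylmagnesium chloride | Cl[Mg]c1cc(OCc2ccccc2)c(OCc2ccccc2)cc1Br
F2 | step 6 | methyl 4,5-bis(benzyloxy)-2-bromobenzoate | COC(=O)c1cc(OCc2ccccc2)c(OCc2ccccc2)cc1Br
F3 | step 6 | [2,6-bis(benzyloxy)-4-(methoxymethoxy)phenyl]zinc chloride | COCOc1cc(OCc2ccccc2)c([Zn]Cl)c(OCc2ccccc2)c1
F4 | step 6 | methyl 4,5-bis(benzyloxy)-2-[2,6-bis(benzyloxy)-4-(methoxymethoxy)phenyl]benzoate | COC(=O)c1cc(OCc2ccccc2)c(OCc2ccccc2)cc1-c1c(OCc2ccccc2)cc(OCOC)cc1OCc1ccccc1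
F5 | step 13 | (E)-2'-hydroxychalcone from 19 and 4-(benzyloxy)benzaldehyde | O=c1cc(-c2cc(OCc3ccccc3)c(OCc3ccccc3)cc2-c2c(OCc3ccccc3)c(C(=O)/C=C/c3ccc(OCc4ccccc4)cc3)c(O)cc2OCc2ccccc2)oc2cc(OCc3ccccc3)cc(OCc3ccccc3)c12
F6 | step 13 | racemic heptabenzyl flavanone | O=C1CC(c2ccc(OCc3ccccc3)cc2)Oc2cc(OCc3ccccc3)c(-c3cc(OCc4ccccc4)c(OCc4ccccc4)cc3-c3cc(=O)c4c(OCc5ccccc5)cc(OCc5ccccc5)cc4o3)c(OCc3ccccc3)c21
F7 | step 13 | (2S)-enantiomer of 23 | O=C1C[C@@H](c2ccc(OCc3ccccc3)cc2)Oc2cc(OCc3ccccc3)c(-c3cc(OCc4ccccc4)c(OCc4ccccc4)cc3-c3cc(=O)c4c(OCc5ccccc5)cc(OCc5ccccc5)cc4o3)c(OCc3ccccc3)c21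
F8 | step 11 | 2,4-bis(benzyloxy)-3-{4,5-bis(benzyloxy)-2-[5,7-bis(benzyloxy)-4-oxo-4H-chromen-2-yl]phenyl}-6-hydroxybenzaldehyde | O=c1cc(-c2cc(OCc3ccccc3)c(OCc3ccccc3)cc2-c2c(OCc3ccccc3)c(C=O)c(O)cc2OCc2ccccc2)oc2cc(OCc3ccccc3)cc(OCc3ccccc3)c12
F9 | step 11 | 1-hydroxyethyl analogue of 19 (secondary alcohol in place of the acetyl group, racemic at the carbinol carbon) | O=c1cc(-c2cc(OCc3ccccc3)c(OCc3ccccc3)cc2-c2c(OCc3ccccc3)c(C(C)O)c(O)cc2OCc2ccccc2)oc2cc(OCc3ccccc3)cc(OCc3ccccc3)c12
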